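**Retrosynthetic overview**

- The strategy rests on one feature (germacrane numbering): C4 is the γ-carbon of the vinylogous ester O–C3=C2–C1=O of the 3(2H)-furanone ring and is bonded to the carbinol carbon C5 of the ten-membered carbocycle C1–C10. C4–C5 is therefore a vinylogous aldol bond; cutting it (5-acetate removed, C4/C15 diol as acetonide) opens the carbocycle to a C4–H furanone tethered to a lactone-bound C5 aldehyde.
- C7–C8 is cut next by a Barbier allylation of a furanone acetaldehyde with a 3-(bromomethyl)butenolide, which creates the α-methylene lactone. Its chair transition state gives the 8-epi carbinol, so the methacrylate is put on by Mitsunobu inversion.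
- The furanone comes from Claisen acylation of a citramalate-derived α-hydroxy methyl ketone with the glycerate ester, then cyclodehydration. C10 and C6 are taken from the chiral pool.
- Ring order: furanone ring (step 7), α-methylene lactone ring (step 13, from the butenolide), ten-membered carbocycle (step 17); acetylation and acetonide hydrolysis finish the synthesis.

Key step: step 17

Remark on the chemistry: germacrane numbering is used for the late compounds. The glycerate-derived C4 centre is drawn R throughout, but its configuration is irrelevant because C4 becomes planar in step 17. The indium allylation is assumed to follow the chair transition state usual for ring-locked 3-(bromomethyl)butenolides.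

**Route**

Step 1
Reactants: 1 (S)-citramalic acid
Product: 2 2-[(4S)-2,2,4-trimethyl-5-oxo-1,3-dioxolan-4-yl]acetic acid
Conditions: 2,2-dimethoxypropane, TsOH·H2O (cat.), acetone, rt
Reagents that add atoms: 2,2-dimethoxypropane, COC(C)(C)OC
Why: Acid-catalysed acetonide (dioxolanone) formation engages only the α-hydroxy acid unit, which differentiates the two carboxyl groups and leaves the quaternary centre (future C10) untouched.

Step 2
Reactants: 2 2-[(4S)-2,2,4-trimethyl-5-oxo-1,3-dioxolan-4-yl]acetic acid
Product: 3 (5S)-5-(2-hydroxyethyl)-2,2,5-trimethyl-1,3-dioxolan-4-one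
Conditions: BH3·SMe2, THF, 0 °C to rt; aqueous work-up
Reagents that add atoms: none
Why: Chemoselective borane reduction of a free carboxylic acid in the presence of the dioxolanone; the crude alcohol is silylated at once to forestall lactonisation.

Step 3
Reactants: 3 (5S)-5-(2-hydroxyethyl)-2,2,5-trimethyl-1,3-dioxolan-4-one
Product: 4 (5S)-5-[2-(tert-butyldimethylsilyloxy)ethyl]-2,2,5-trimethyl-1,3-dioxolan-4-one
Conditions: TBSCl, imidazole, CH2Cl2, 0 °C
Reagents that add atoms: tert-butyldimethylsilyl chloride, CC(C)(C)[Si](C)(C)Cl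
Why: Standard silylation of a primary alcohol; the TBS ether survives the basic steps that follow.

Step 4
Reactants: 4 (5S)-5-[2-(tert-butyldimethylsilyloxy)ethyl]-2,2,5-trimethyl-1,3-dioxolan-4-one
Product: 5 (2S)-4-(tert-butyldimethylsilyloxy)-2-hydroxy-N-methoxy-N,2-dimethylbutanamide
Conditions: MeNH(OMe)·HCl, i-PrMgCl, THF, −20 to 0 °C
Reagents that add atoms: N,O-dimethylhydroxylamine hydrochloride, CNOC.Cl
Why: Weinreb amide formation by aminolysis of the activated dioxolanone with the magnesium amide, which releases acetone and the tertiary alkoxide without touching the stereocentre.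

Step 5
Reactants: 5 (2S)-4-(tert-butyldimethylsilyloxy)-2-hydroxy-N-methoxy-N,2-dimethylbutanamide
Product: 6 (3S)-5-(tert-butyldimethylsilyloxy)-3-hydroxy-3-methylpentan-2-one
Conditions: MeMgBr (3 equiv), THF, −78 to 0 °C; aq. NH4Cl
Reagents that add atoms: methylmagnesium bromide, C[Mg]Br
Why: Weinreb ketone synthesis; the chelated tetrahedral intermediate prevents over-addition, and the first equivalent only deprotonates the tertiary hydroxyl.

Step 6
Reactants: 6 (3S)-5-(tert-butyldimethylsilyloxy)-3-hydroxy-3-methylpentan-2-one; 7 methyl (4R)-2,2-dimethyl-1,3-dioxolane-4-carboxylate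
Product: 8 (4S)-6-(tert-butyldimethylsilyloxy)-1-[(4R)-2,2-dimethyl-1,3-dioxolan-4-yl]-4-hydroxy-4-methylhexane-1,3-dione
Conditions: LiHMDS (3.2 equiv), THF, −78 °C; then 7, −78 to −10 °C; aq. NH4Cl
Reagents that add atoms: none
Why: Claisen condensation: the alkoxide–enolate of 6 (only the methyl group is enolisable) C-acylates the activated α-alkoxy ester, and the third equivalent of base removes the product as its diketonate, which drives the reaction.

Step 7
Reactants: 8 (4S)-6-(tert-butyldimethylsilyloxy)-1-[(4R)-2,2-dimethyl-1,3-dioxolan-4-yl]-4-hydroxy-4-methylhexane-1,3-dione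
Product: 9 (2S)-2-[2-(tert-butyldimethylsilyloxy)ethyl]-5-[(4R)-2,2-dimethyl-1,3-dioxolan-4-yl]-2-methylfuran-3(2H)-one
Conditions: PPTS (cat.), 4 Å MS, toluene, 50 °C
Reagents that add atoms: none
Why: Acid-catalysed cyclodehydration of an α′-hydroxy 1,3-diketone, the standard 3(2H)-furanone synthesis: the tertiary hydroxyl adds to the distal carbonyl and the hemiketal loses water, while the weak anhydrous acid spares acetonide and silyl ether.

Step 8
Reactants: 9 (2S)-2-[2-(tert-butyldimethylsilyloxy)ethyl]-5-[(4R)-2,2-dimethyl-1,3-dioxolan-4-yl]-2-methylfuran-3(2H)-one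
Product: 10 (2S)-5-[(4R)-2,2-dimethyl-1,3-dioxolan-4-yl]-2-(2-hydroxyethyl)-2-methylfuran-3(2H)-one
Conditions: HF·pyridine, pyridine, THF, 0 °C to rt
Reagents that add atoms: none
Why: Buffered fluoride desilylation of a primary TBS ether, which leaves the acetonide and the furanone intact.

Step 9
Reactants: 10 (2S)-5-[(4R)-2,2-dimethyl-1,3-dioxolan-4-yl]-2-(2-hydroxyethyl)-2-methylfuran-3(2H)-one
Product: 11 2-[(2S)-5-[(4R)-2,2-dimethyl-1,3-dioxolan-4-yl]-2-methyl-3-oxo-2,3-dihydrofuran-2-yl]acetaldehyde
Conditions: Dess–Martin periodinane, NaHCO3, CH2Cl2, 0 °C to rt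
Reagents that add atoms: none
Why: Dess–Martin oxidation under buffered, base-free conditions gives the β-alkoxy aldehyde without β-elimination of the furanone oxygen; it is used directly.

Step 10
Reactants: 12 (5S)-5-(hydroxymethyl)furan-2(5H)-one
Product: 13 (5S)-5-[(tert-butyldimethylsilyloxy)methyl]furan-2(5H)-one
Conditions: TBSCl, imidazole, CH2Cl2, 0 °C to rt
Reagents that add atoms: tert-butyldimethylsilyl chloride, CC(C)(C)[Si](C)(C)Cl
Why: Standard silylation of the primary alcohol (future C5 oxygen) under conditions too mild to epimerise the γ-centre (future C6).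

Step 11
Reactants: 13 (5S)-5-[(tert-butyldimethylsilyloxy)methyl]furan-2(5H)-one
Product: 14 (5S)-5-[(tert-butyldimethylsilyloxy)methyl]-3-(hydroxymethyl)furan-2(5H)-one
Conditions: aq. HCHO (37%), PBu3 (cat.), THF, rt
Reagents that add atoms: formaldehyde, C=O
Why: Morita–Baylis–Hillman hydroxymethylation: the phosphine adds to the butenolide β-carbon, the enolate captures formaldehyde at the α-carbon and elimination restores the alkene, the weakly basic catalyst leaving the γ-stereocentre alone.

Step 12
Reactants: 14 (5S)-5-[(tert-butyldimethylsilyloxy)methyl]-3-(hydroxymethyl)furan-2(5H)-one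
Product: 15 (5S)-3-(bromomethyl)-5-[(tert-butyldimethylsilyloxy)methyl]furan-2(5H)-one
Conditions: CBr4, PPh3, CH2Cl2, 0 °C
Reagents that add atoms: carbon tetrabromide, BrC(Br)(Br)Br
Why: Appel bromination of a primary allylic alcohol under neutral conditions.

Step 13
Reactants: 11 2-[(2S)-5-[(4R)-2,2-dimethyl-1,3-dioxolan-4-yl]-2-methyl-3-oxo-2,3-dihydrofuran-2-yl]acetaldehyde; 15 (5S)-3-(bromomethyl)-5-[(tert-butyldimethylsilyloxy)methyl]furan-2(5H)-one
Product: 17 (6S,7R,8S,10S)-seco alcohol: (4R,5S)-5-[(tert-butyldimethylsilyloxy)methyl]-3-methylidene-oxolan-2-one carrying at C4 the (1S)-1-hydroxy-2-[(2S)-5-((4R)-2,2-dimethyl-1,3-dioxolan-4-yl)-2-methyl-3-oxofuran-2-yl]ethyl group, via allylindium bromide 16 (not isolated)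
Conditions: In powder, THF/H2O (1:1), rt
Reagents that add atoms: none
Why: Barbier-type indium allylation (SE2′): the allylindium adds through its ring carbon anti to the C6 side chain (C6/C7 trans), and the Zimmerman–Traxler chair with the ring-locked E-type allyl unit should give the 7,8-anti carbinol, that is 8S, the epimer of the target at C8.

Step 14
Reactants: 17 (6S,7R,8S,10S)-seco alcohol; 18 methacrylic acid
Product: 19 (6S,7R,8R,10S)-seco methacrylate: the C8 methacrylate ester of inverted configuration, C5 still as TBS ether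
Conditions: PPh3, DIAD, THF, 0 °C to rt
Reagents that add atoms: none
Why: Mitsunobu esterification: SN2 displacement of the C8 alkoxyphosphonium ion by methacrylate inverts 8S to the required 8R and installs the ester in the same step.

Step 15
Reactants: 19 (6S,7R,8R,10S)-seco methacrylate
Product: 20 (6S,7R,8R,10S)-seco methacrylate with free C5 primary alcohol
Conditions: HF·pyridine, pyridine, THF, 0 °C
Reagents that add atoms: none
Why: Buffered fluoride desilylation of the primary TBS ether, tolerated by the acetonide, the methacrylate and the α-methylene lactone.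

Step 16
Reactants: 20 (6S,7R,8R,10S)-seco methacrylate with free C5 primary alcohol
Product: 21 (6S,7R,8R,10S)-seco aldehyde: furanone with the C4–H glycerate acetonide at C3 and the lactone-bound C5 aldehyde
Conditions: Dess–Martin periodinane, NaHCO3, CH2Cl2, 0 °C
Reagents that add atoms: none
Why: Dess–Martin oxidation under buffered conditions gives the configurationally labile α-acyloxy aldehyde without epimerising C6; it is used at once.

Step 17
Reactants: 21 (6S,7R,8R,10S)-seco aldehyde
Product: 24 (4R,5S,6S,7R,8R,10S)-5-hydroxy macrocycle as C4/C15 acetonide, via trimethylsilyl dienol ether 22 (not isolated), via C5 trimethylsilyl ether 23 (not isolated)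
Conditions: TMSOTf (2.0 equiv), i-Pr2NEt (1.3 equiv), CH2Cl2 (0.002 M), −78 to −40 °C; then aq. citric acid, THF, 0 °C
Reagents that add atoms: none
Why: TMSOTf silylates the furanone carbonyl, the most Lewis-basic oxygen of the molecule, and the amine removes the C4 proton of the resulting 1-alkoxy-3-siloxyallyl cation to give the exocyclic silyl dienol ether, whose doubly oxygen-substituted C4 adds to the silyl-activated C5 aldehyde and regenerates the furanone as the C5 silyl ether, which the acidic work-up cleaves. This is an intramolecular vinylogous Mukaiyama aldol of the type known for 5-alkyl-3(2H)-furanone dienol ethers with aldehydes and acetals, medium-ring closure included. The carbocycle closes by 10-exo-trig attack on the aldehyde (nine-membered if counted through the ring oxygen), and attack through C4 and not C2 follows because only C4 restores the conjugated furanone and the five-atom tether delivers C5 to it. C5 (S) is set by the C6 stereocentre in a polar Felkin–Anh arrangement under monodentate silyl activation, with the C6–O bond anti to the incoming C4, which gives the 5,6-anti relationship. C4 (R) is set by two elements together: the C10 centre places C9 and hence the tether on one face of the furan so that C5 can reach only that face, and the bond forms from the Z dienol ether (acetal oxygen syn to the ring oxygen), expected to react faster than the E isomer with which it should equilibrate through the silylated cation, because it puts the small oxygen and not C15H2 next to C6 and opposes the C4–O and C5=O dipoles. The step needs the furanone and not the α-acyloxy aldehyde to be enolised, which rests on the far higher basicity of the vinylogous ester carbonyl towards the silyl triflate at low temperature with only a small excess of hindered amine.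

Step 18
Reactants: 24 (4R,5S,6S,7R,8R,10S)-5-hydroxy macrocycle as C4/C15 acetonide
Product: 25 (4R,5S,6S,7R,8R,10S)-5-acetoxy macrocycle as C4/C15 acetonide
Conditions: Ac2O, DMAP (cat.), pyridine, CH2Cl2, 0 °C to rt
Reagents that add atoms: acetic anhydride, CC(=O)OC(C)=O
Why: DMAP-catalysed acetylation of the only free hydroxyl; the weak base does not form the alkoxide that a retro-aldol would need.

Step 19
Reactants: 25 (4R,5S,6S,7R,8R,10S)-5-acetoxy macrocycle as C4/C15 acetonide
Product: 26 CNP0275292.1, (4R,5S,6S,7R,8R,10S)-5-acetoxy-4,15-dihydroxy-8-methacryloyloxy furanone germacranolide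
Conditions: AcOH/H2O (4:1), 45 °C
Reagents that add atoms: none
Why: Mild aqueous acid hydrolysis of the acetonide frees the C4 tertiary and C15 primary hydroxyls under conditions that spare both esters and both lactone-type rings and do not promote acetyl migration.

**Compound list**

1 | (S)-citramalic acid | C[C@](O)(CC(=O)O)C(=O)O | starting material
2 | 2-[(4S)-2,2,4-trimethyl-5-oxo-1,3-dioxolan-4-yl]acetic acid | C[C@@]1(CC(=O)O)OC(C)(C)OC1=O | intermediate
3 | (5S)-5-(2-hydroxyethyl)-2,2,5-trimethyl-1,3-dioxolan-4-one | C[C@@]1(CCO)OC(C)(C)OC1=O | intermediate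
4 | (5S)-5-[2-(tert-butyldimethylsilyloxy)ethyl]-2,2,5-trimethyl-1,3-dioxolan-4-one | C[C@@]1(CCO[Si](C)(C)C(C)(C)C)OC(C)(C)OC1=O | intermediate
5 | (2S)-4-(tert-butyldimethylsilyloxy)-2-hydroxy-N-methoxy-N,2-dimethylbutanamide | CON(C)C(=O)[C@@](C)(O)CCO[Si](C)(C)C(C)(C)C | intermediate
6 | (3S)-5-(tert-butyldimethylsilyloxy)-3-hydroxy-3-methylpentan-2-one | CC(=O)[C@@](C)(O)CCO[Si](C)(C)C(C)(C)C | intermediate
7 | methyl (4R)-2,2-dimethyl-1,3-dioxolane-4-carboxylate | COC(=O)[C@H]1COC(C)(C)O1 | starting material
8 | (4S)-6-(tert-butyldimethylsilyloxy)-1-[(4R)-2,2-dimethyl-1,3-dioxolan-4-yl]-4-hydroxy-4-methylhexane-1,3-dione | O=C(CC(=O)[C@@](C)(O)CCO[Si](C)(C)C(C)(C)C)[C@H]1COC(C)(C)O1 | intermediate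
9 | (2S)-2-[2-(tert-butyldimethylsilyloxy)ethyl]-5-[(4R)-2,2-dimethyl-1,3-dioxolan-4-yl]-2-methylfuran-3(2H)-one | C[C@@]1(CCO[Si](C)(C)C(C)(C)C)OC(=CC1=O)[C@H]1COC(C)(C)O1 | intermediate
10 | (2S)-5-[(4R)-2,2-dimethyl-1,3-dioxolan-4-yl]-2-(2-hydroxyethyl)-2-methylfuran-3(2H)-one | C[C@@]1(CCO)OC(=CC1=O)[C@H]1COC(C)(C)O1 | intermediate
11 | 2-[(2S)-5-[(4R)-2,2-dimethyl-1,3-dioxolan-4-yl]-2-methyl-3-oxo-2,3-dihydrofuran-2-yl]acetaldehyde | C[C@@]1(CC=O)OC(=CC1=O)[C@H]1COC(C)(C)O1 | intermediate
12 | (5S)-5-(hydroxymethyl)furan-2(5H)-one | OC[C@H]1OC(=O)C=C1 | starting material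
13 | (5S)-5-[(tert-butyldimethylsilyloxy)methyl]furan-2(5H)-one | CC(C)(C)[Si](C)(C)OC[C@H]1OC(=O)C=C1 | intermediate
14 | (5S)-5-[(tert-butyldimethylsilyloxy)methyl]-3-(hydroxymethyl)furan-2(5H)-one | CC(C)(C)[Si](C)(C)OC[C@H]1OC(=O)C(CO)=C1 | intermediate
15 | (5S)-3-(bromomethyl)-5-[(tert-butyldimethylsilyloxy)methyl]furan-2(5H)-one | CC(C)(C)[Si](C)(C)OC[C@H]1OC(=O)C(CBr)=C1 | intermediate
16 | allylindium bromide from 15, drawn as the dibromide (not isolated) | CC(C)(C)[Si](C)(C)OC[C@H]1OC(=O)C(C[In](Br)Br)=C1 | intermediate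
17 | (6S,7R,8S,10S)-seco alcohol (α-methylene lactone, C8–OH, C5–OTBS) | CC(C)(C)[Si](C)(C)OC[C@H]1OC(=O)C(=C)[C@@H]1[C@@H](O)C[C@]2(C)OC(=CC2=O)[C@H]3COC(C)(C)O3 | intermediate
18 | methacrylic acid | C=C(C)C(=O)O | starting material
19 | (6S,7R,8R,10S)-seco methacrylate, C5–OTBS | CC(C)(C)[Si](C)(C)OC[C@H]1OC(=O)C(=C)[C@@H]1[C@H](OC(=O)C(C)=C)C[C@]2(C)OC(=CC2=O)[C@H]3COC(C)(C)O3 | intermediate
20 | (6S,7R,8R,10S)-seco methacrylate, C5–OH | OC[C@H]1OC(=O)C(=C)[C@@H]1[C@H](OC(=O)C(C)=C)C[C@]2(C)OC(=CC2=O)[C@H]3COC(C)(C)O3 | intermediate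
21 | (6S,7R,8R,10S)-seco aldehyde (key-step precursor) | O=C[C@H]1OC(=O)C(=C)[C@@H]1[C@H](OC(=O)C(C)=C)C[C@]2(C)OC(=CC2=O)[C@H]3COC(C)(C)O3 | intermediate
22 | (Z)-trimethylsilyl dienol ether of 21 (not isolated) | O=C[C@H]1OC(=O)C(=C)[C@@H]1[C@H](OC(=O)C(C)=C)C[C@]2(C)O/C(C=C2O[Si](C)(C)C)=C3/COC(C)(C)O3 | intermediate
23 | C5 trimethylsilyl ether of the macrocycle (not isolated) | C=C(C)C(=O)O[C@@H]1C[C@]2(C)OC(=CC2=O)[C@@]3(COC(C)(C)O3)[C@@H](O[Si](C)(C)C)[C@H]2OC(=O)C(=C)[C@@H]21 | intermediate
24 | (4R,5S,6S,7R,8R,10S)-5-hydroxy macrocycle, C4/C15 acetonide | C=C(C)C(=O)O[C@@H]1C[C@]2(C)OC(=CC2=O)[C@@]3(COC(C)(C)O3)[C@@H](O)[C@H]2OC(=O)C(=C)[C@@H]21 | intermediate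
25 | (4R,5S,6S,7R,8R,10S)-5-acetoxy macrocycle, C4/C15 acetonide | C=C(C)C(=O)O[C@@H]1C[C@]2(C)OC(=CC2=O)[C@@]3(COC(C)(C)O3)[C@@H](OC(C)=O)[C@H]2OC(=O)C(=C)[C@@H]21 | intermediate
26 | CNP0275292.1 | C=C(C)C(=O)O[C@@H]1C[C@]2(C)OC(=CC2=O)[C@@](O)(CO)[C@@H](OC(C)=O)[C@H]2OC(=O)C(=C)[C@@H]21 | target

**Step count**

Total: 19 steps. Longest linear sequence: 16 steps (steps 1–9, then 13–19); the butenolide branch (steps 10–12) joins at step 13.

**Steps most likely to fail**

1. Step 17. Three processes threaten it: enolisation of the α-acyloxy aldehyde in competition with the furanone, with loss of the C6 configuration; ring closure from the E dienol ether, which would deliver the C4 epimer; and intermolecular aldol addition in place of ring closure. Ionisation of the allylic C15–O bond of the dienol ether by the silyl triflate is a further possibility. The fallback sets out from 21 and returns at 24; it removes the enolisable carbonyl before the furanone is enolised and uses an oxocarbenium ion as electrophile. Aldehyde 21 is converted with 4-methoxybenzyl trimethylsilyl ether and catalytic TMSOTf at −78 °C into the bis(4-methoxybenzyl) acetal F1. TBSOTf and Et3N then give the tert-butyldimethylsilyl dienol ether F2. Slow addition of F2 to BF3·OEt2 in CH2Cl2 at −78 °C under high dilution (Mukaiyama aldol addition to an acetal, the variant with direct precedent for medium-ring closure on 5-alkylfuranones) gives the C5 4-methoxybenzyl ether of the macrocycle F3. DDQ in wet CH2Cl2 removes the benzyl group to give 24.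

2. Step 14. Displacement at C8, which is flanked by C7 and a neopentyl-type C9, may be slow, and E2 elimination towards C7 to a conjugated diene may compete. The fallback sets out from 17 and returns at 19; it replaces the phosphonium activation by a sulfonate. Alcohol 17 is treated with chloromethanesulfonyl chloride and pyridine to give the C8 chloromethanesulfonate F4, which is displaced with inversion by cesium methacrylate (from 18 and Cs2CO3) with 18-crown-6 in toluene to give 19.

3. Step 11. The butenolide is a sluggish Baylis–Hillman acceptor; the catalyst may be consumed by formaldehyde, and prolonged exposure may epimerise the γ-centre or open the lactone. The fallback sets out from 13 and returns at 14; it builds the C–C bond by cross-coupling. α-Iodination of 13 with I2 and pyridine gives the (5S)-3-iodobutenolide F5, and Stille coupling with (tributylstannyl)methanol and Pd(PPh3)4 gives 14.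

**Further compounds**

F1 | step 17 | bis(4-methoxybenzyl) acetal of aldehyde 21 | COc1ccc(cc1)COC(OCc1ccc(OC)cc1)[C@H]1OC(=O)C(=C)[C@@H]1[C@H](OC(=O)C(C)=C)C[C@]2(C)OC(=CC2=O)[C@H]3COC(C)(C)O3
F2 | step 17 | (Z)-tert-butyldimethylsilyl dienol ether of F1 | COc1ccc(cc1)COC(OCc1ccc(OC)cc1)[C@H]1OC(=O)C(=C)[C@@H]1[C@H](OC(=O)C(C)=C)C[C@]2(C)O/C(C=C2O[Si](C)(C)C(C)(C)C)=C3/COC(C)(C)O3
F3 | step 17 | C5 4-methoxybenzyl ether of macrocycle 24 | C=C(C)C(=O)O[C@@H]1C[C@]2(C)OC(=CC2=O)[C@@]3(COC(C)(C)O3)[C@@H](OCc4ccc(OC)cc4)[C@H]2OC(=O)C(=C)[C@@H]21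
F4 | step 14 | C8 chloromethanesulfonate of alcohol 17 | CC(C)(C)[Si](C)(C)OC[C@H]1OC(=O)C(=C)[C@@H]1[C@@H](OS(=O)(=O)CCl)C[C@]2(C)OC(=CC2=O)[C@H]3COC(C)(C)O3
F5 | step 11 | (5S)-5-[(tert-butyldimethylsilyloxy)methyl]-3-iodofuran-2(5H)-one | CC(C)(C)[Si](C)(C)OC[C@H]1OC(=O)C(I)=C1
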